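## The problem

The target is a dimer of two 4-aryl-3,4-dihydrocoumarins joined through the C3–C3' bond. Unit A carries a phloroglucinol-type ring A (5,7-dihydroxy), unit B a fully oxygenated ring B (5',6',7',8'-tetrahydroxy), and each C4 bears a 4-hydroxyphenyl group. The four stereocentres C4, C3, C3' and C4' are contiguous on what is in effect a 2,3-disubstituted succinate; reading the structure gives (3R,4R,3'S,4'R), with unit A trans and unit B cis. The cis pair of unit B is the less stable arrangement, and C3 and C3' are both α to aryl ester carbonyls. Unit B must therefore be set kinetically and kept away from base, while unit A and the C3/C3' relationship have to be created under reagent control in the presence of the first pair, ideally with the C3' centre helping. The aryl lactones are acyl donors and are cleaved by nucleophiles, and the pentahydroxyphenyl ring B oxidises readily once unmasked, so the phenols should stay protected until the last step and be released without base. Both oxygenated rings are symmetric about their bond to C4 or C4', so lactone regiochemistry on either ring is degenerate. The enabling feature is that C4 carries a 4-hydroxyphenyl ring and, through C4a, a ring A oxygen (O1) in the ortho position. C4 is thus the methide carbon of a para-quinone methide with a neighbouring phenol ready to accept an acyl group, and a two-carbon enolate unit (C2–C3) can form C3–C4 and C2–O1 in one catalytic event. C4' of unit B offers the same logic through an ortho-quinone methide.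

## Retrosynthesis

**19 to 18.** No skeletal bond is cut first: the eight phenols of 19 are traced to the seven methyl ethers and one free phenol of 18. Methyl ethers are preferred to benzyl ethers because ring B can be bought as its tetramethyl ether 1 and would otherwise have to be built. A single Lewis-acid demethylation then frees everything at once, so the oxidation-prone ring is exposed only in the last flask. The free 4-hydroxyphenyl group of 18 is not a protecting-group choice but the trace of the bond construction before it. The forward step must remove seven methyl groups without cleaving or epimerising two aryl lactones; ring symmetry makes any acyl migration degenerate.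

**18 to 10 and 15.** The bonds C3–C4 and C2–O1 are cut, opening lactone A. This gives the unit B acetic acid 10, which keeps the C3'/C4' pair intact, and the achiral para-quinone methide 17, stored as its sulfinate adduct 15. The neighbouring cuts are weaker. Cutting C3–C3' would ask for a stereocontrolled coupling of two lactone enolates, and cutting C4–C4a (Friedel–Crafts) would leave C3 uncontrolled. The chosen cut halves the molecule, forms two stereocentres in the C–C bond-forming step and uses the ortho oxygen for ring closure. The forward reaction must enolise the side-chain CH2 of an activated 10 catalytically without touching C3', and add to C4 anti and on the face dictated by the catalyst.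

**10 to 6 and 7.** Acid 10 comes from its tert-butyl ester 9, an ester that acid removes without opening the aryl lactone. In 9 the bonds C3'–C4' and C2'–O1' are cut, the same disconnection as in unit A but through the ortho-quinone methide 8 (stored as sulfone 6) and the four-carbon aldehyde ester 7. A carbene-bound enolate is chosen here because its endo (4+2) annulation gives the cis lactone, which thermodynamics would not provide. The alternative of reducing a coumarin would need a face-selective hydrogenation of a tetrasubstituted alkene. Both precursors are achiral and small; the forward reaction must be cis-selective and enantioselective and must not epimerise C3' afterwards.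

**6 to 4 and 5, and 4 to 1.** In 6 the C4'–C4a' bond and the C–S bond are cut, giving phenol 4, aldehyde 5 and a sulfinate. Phenol 4 has a single free ring position, ortho to the hydroxyl, so a three-component condensation can only give 6. Phenol 4 is traced to commercial 1 by exchanging the C–O bond for C–H via lithiation (2) and borylation (3).

**15 to 11 and 12.** The C–S bond of 15 is cut to carbinol 14, and 14 is cut between C4 and the 4-oxygenated phenyl ring into aldehyde 12 and the aryl Grignard reagent 13, made from bromide 11. Placing the carbonyl on ring A fixes the regiochemistry, whereas a Friedel–Crafts reaction of the corresponding dimethoxyphenol could attack two kinds of position. The acetal on 11 survives the organometallic step and falls off in the acidic sulfination, leaving the para-phenol that the quinone methide needs.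

## Roads not taken

**Alternative 1:** ring B is grown rather than bought. The cut runs through the benzene ring of unit B (C4a'–C5' and the bonds formed when a cyclobutenone opens) and leads to the squaric ester adduct A2, in which a dihydropyran already carries C3', C4' and a masked C2'. In the forward step, heating A2 opens the four-membered ring to a dienylketene, and 6π electrocyclisation followed by tautomerisation gives the chroman hydroquinone A1.
- Merits: the pentaoxygenated arene is assembled with full regiocontrol and differentiated oxygens, under neutral thermal conditions with no catalyst, and the cis C3'/C4' pair sits on a simple heterocycle before the sensitive arene exists.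
- Weak points: ring B of the target is uniformly hydroxylated, so the differentiation is paid for and not used. A1 is still far from the unit B lactone: the lactol ether must be oxidised beside a hydroquinone, and the side chain debenzylated and oxidised to the acid. The stereotriad of A2 must be made first, and nothing in this road addresses the C3–C3' junction or unit A.
- Comparison: Alternative 1 is better if differentially substituted ring B analogues were wanted, and it avoids the air-sensitive phenol 4 and the oxidative carbene step. The chosen plan offers in return that 1 delivers the whole ring in one purchase and that acid 10 is reached in four steps.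

**Alternative 2:** lactone A is cut at C4–C4a and C2–O1, so that ring A arrives as free phloroglucinol A5 and C2–C3–C4 as the enal A4, which already carries unit B as a flat 4-arylcoumarin on its α-carbon. In the forward step, a chiral carbene and a quinone oxidant convert A4 into an α,β-unsaturated acyl azolium; A5 adds at the carbonyl, a Coates–Claisen shift forms C4–C4a and lactonisation gives A3.
- Merits: no protecting groups on ring A, no quinone methide precursor, and a symmetric nucleophile with no regiochemical question.
- Weak points: α-branched, β-aryl acyl azoliums are sluggish and the α-substituent here is a bulky coumarin. C3 is set by protonation rather than in the C–C bond-forming step, and in A3 its hydrogen is both α to the lactone and allylic, so it is easily lost. C3' and C4' would still have to be made by cis hydrogenation of a tetrasubstituted, electron-rich alkene on one face, for which there is no dependable method.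
- Comparison: Alternative 2 is superior in protecting-group economy and avoids the unhindered quinone methide 17 with its free phenols. The chosen plan sets against this that all four stereocentres arise in two C–C bond-forming annulations with predictable models and that no reduction is left for the end.

**Alternative 3:** the same two annulations in the opposite order, with lactone B cut last at C3'–C4' and C2'–O1'. In the forward step, a chiral triazolium-derived carbene converts the activated ester A7 of the trans unit A acetic acid into an azolium enolate, which adds across ortho-quinone methide 8 (from 6) in an endo (4+2) sense to give the octamethyl ether A6.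
- Merits: azolium enolates of alkanoic acyl donors are routine, and in this respect Alternative 3 is better than the chosen key step, whose ammonium enolate is the uncertain element. Quinone methide 8 is hindered and has no free phenol, so neither self-condensation nor O-acylation interferes, and the fragile cis lactone is made last.
- Weak points: the difficulty is moved, not removed. A7 must first be obtained as a trans lactone with a CH2 acyl handle, which is again a quinone methide addition of an alkanoic enolate. The final coupling pairs the most hindered electrophile (8) with a β-branched enolate, and A6 needs eight demethylations.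
- Comparison: the two orders are about equal in length. The chosen order gives the hindered 8 the smallest enolate partner (from 7), reserves the hindered enolate for the far more electrophilic 17, and is predicted to have the C3' centre reinforce the catalyst. Alternative 3 stays the natural reserve if the ammonium enolate of 10 cannot be formed.

Key step: step 7

Assumption: the absolute sense of induction of the isothiourea (step 7) is assigned from its accepted transition-state model, and the antipode would be used if a first run showed the opposite sense. Step 3 is written for the enantiomer of the triazolium catalyst that gives the drawn configuration, as checked in a first run; both catalysts exist in either enantiomeric form.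

## Route

Step 1
Reactants: 1 1,2,3,4-tetramethoxybenzene
Product: 4 2,3,4,5-tetramethoxyphenol, via aryllithium 2 (not isolated), via dimethyl arylboronate 3 (not isolated)
Conditions: n-BuLi, TMEDA, THF, 0 °C; B(OMe)3, −78 °C to rt; then AcOH, 30% H2O2, 0 °C to rt
Reagents that add atoms: hydrogen peroxide, OO
Why: Directed ortho-lithiation at the only kind of ring C–H (next to a methoxy group), borylation and oxidative C–B to C–O exchange, a standard lithiation–borylation–oxidation phenol synthesis. The acidic peroxide stage keeps the electron-rich phenol protonated and away from quinone formation.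

Step 2
Reactants: 4 2,3,4,5-tetramethoxyphenol; 5 4-methoxybenzaldehyde
Product: 6 rac-2,3,4,5-tetramethoxy-6-[(4-methoxyphenyl)(4-methylbenzenesulfonyl)methyl]phenol
Conditions: 4-MeC6H4SO2Na, HCO2H/H2O, rt
Reagents that add atoms: sodium 4-methylbenzenesulfinate, [Na+].[O-]S(=O)c1ccc(C)cc1
Why: Acid-mediated three-component Friedel–Crafts hydroxyalkylation and sulfination, as known for electron-rich phenols and naphthols: the single free position of 4, ortho to the hydroxyl, attacks the protonated aldehyde and the doubly stabilised benzylic cation is captured by sulfinate at sulfur. With only one open position the regiochemistry cannot vary.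

Step 3
Reactants: 6 rac-2,3,4,5-tetramethoxy-6-[(4-methoxyphenyl)(4-methylbenzenesulfonyl)methyl]phenol; 7 tert-butyl 4-oxobutanoate
Product: 9 tert-butyl 2-[(3R,4R)-5,6,7,8-tetramethoxy-4-(4-methoxyphenyl)-2-oxo-3,4-dihydro-2H-chromen-3-yl]acetate (3,4-cis), via ortho-quinone methide 8 (not isolated)
Conditions: cis-2-mesityl-5a,10b-dihydro-4H,6H-indeno[2,1-b][1,2,4]triazolo[4,3-d][1,4]oxazin-2-ium tetrafluoroborate (15 mol%, of the handedness that delivers 9), 3,3',5,5'-tetra-tert-butyldiphenoquinone, K2CO3, 4 Å MS, toluene, rt
Reagents that add atoms: none
Why: Carbonate eliminates sulfinate from 6 to give 8, while the carbene adds to 7, the hydroxy-enamine is oxidised by the diphenoquinone to an acyl azolium and deprotonation gives the (Z)-azolium enolate (oxidative carbene enolate catalysis). This enolate and 8 combine in an endo hetero-Diels–Alder-type (4+2) annulation that places the C3 and C4 substituents cis. The aminoindane backbone shields one enolate face, and the catalyst enantiomer is chosen to set (3R,4R).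

Step 4
Reactants: 9 tert-butyl 2-[(3R,4R)-5,6,7,8-tetramethoxy-4-(4-methoxyphenyl)-2-oxo-3,4-dihydro-2H-chromen-3-yl]acetate
Product: 10 2-[(3R,4R)-5,6,7,8-tetramethoxy-4-(4-methoxyphenyl)-2-oxo-3,4-dihydro-2H-chromen-3-yl]acetic acid (3,4-cis)
Conditions: CF3CO2H, CH2Cl2, 0 °C to rt
Reagents that add atoms: none
Why: Acidolysis of the tert-butyl ester with loss of 2-methylpropene; the aryl lactone and the methyl ethers are inert to anhydrous trifluoroacetic acid, and no base reaches the cis C3 centre.

Step 5
Reactants: 11 rac-2-(4-bromophenoxy)oxane; 12 2-hydroxy-4,6-dimethoxybenzaldehyde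
Product: 14 2-{hydroxy[4-(oxan-2-yloxy)phenyl]methyl}-3,5-dimethoxyphenol (mixture of racemic diastereomers), via aryl Grignard reagent 13 (not isolated)
Conditions: Mg, THF, 40 °C; then 12 (0.4 equiv relative to 11), THF, 0 °C to rt; aq NH4Cl
Reagents that add atoms: none
Why: Grignard formation and 1,2-addition to a salicylaldehyde: the first equivalent is consumed by the phenol and the magnesium phenoxide still accepts a second at the carbonyl. The acetal is stable to the organometallic, and the aldehyde on ring A fixes the position of the new C–C bond.

Step 6
Reactants: 14 2-{hydroxy[4-(oxan-2-yloxy)phenyl]methyl}-3,5-dimethoxyphenol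
Product: 15 rac-2-[(4-hydroxyphenyl)(4-methylbenzenesulfonyl)methyl]-3,5-dimethoxyphenol
Conditions: 4-MeC6H4SO2Na, HCO2H/H2O/THF, rt
Reagents that add atoms: sodium 4-methylbenzenesulfinate, [Na+].[O-]S(=O)c1ccc(C)cc1
Why: SN1 substitution: in aqueous formic acid the carbinol ionises to a benzhydryl cation stabilised by both oxygenated rings and sulfinate captures it at sulfur. The same medium hydrolyses the tetrahydropyranyl acetal, freeing the para-phenol.

Step 7
Reactants: 10 2-[(3R,4R)-5,6,7,8-tetramethoxy-4-(4-methoxyphenyl)-2-oxo-3,4-dihydro-2H-chromen-3-yl]acetic acid; 15 rac-2-[(4-hydroxyphenyl)(4-methylbenzenesulfonyl)methyl]-3,5-dimethoxyphenol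
Product: 18 (3R,4R)-4-(4-hydroxyphenyl)-5,7-dimethoxy-3-[(3S,4R)-5,6,7,8-tetramethoxy-4-(4-methoxyphenyl)-2-oxo-3,4-dihydro-2H-chromen-3-yl]-3,4-dihydro-2H-chromen-2-one, via mixed pivalic anhydride 16 (not isolated), via para-quinone methide 17 (not isolated)
Conditions: t-BuCOCl, i-Pr2NEt, CH2Cl2, 0 °C; then (2S,3R)-3-isopropyl-2-phenyl-3,4-dihydro-2H-benzo[4,5]thiazolo[3,2-a]pyrimidine (HyperBTM, 20 mol%), i-Pr2NEt, slow addition of 15 (1.5 equiv), CH2Cl2, −40 °C to rt
Reagents that add atoms: none
Why: Proposed new method: the closest known reaction type is the isothiourea-catalysed 1,6-addition–lactonisation of C1-ammonium enolates from arylacetic acids with isolated, 2,6-di-tert-butyl-substituted ortho-hydroxyphenyl para-quinone methides, while ammonium enolates of unactivated alkanoic acids are established with isothioureas only in intramolecular aldol- and Michael-lactonisations, so an alkanoic enolate meeting an unhindered quinone methide made in the flask goes beyond both. The reasoning is that 16 N-acylates the catalyst, the acyl ammonium CH2 (far more acidic than the aryl lactone C3'–H, which i-Pr2NEt cannot remove) is deprotonated to the (Z)-enolate held coplanar by the 1,5 O···S contact, and amine-induced loss of sulfinate from 15 supplies 17, whose electrophilicity greatly exceeds that of the hindered quinone methides of the precedent and should offset a low enolate concentration. The enolate carbon C3 adds to the methide carbon C4 with rearomatisation of the 4-hydroxyphenyl ring, and the ring A phenoxide then attacks the acyl ammonium carbonyl C2, closing lactone A by a 6-exo-trig acyl substitution and releasing the catalyst. C3 is set by the catalyst, whose pseudo-axial C2 phenyl group shields one enolate face; on the allylic-strain model the C3' centre turns its bulky diarylmethyl carbon C4' toward that same face, so catalyst and substrate are expected to be matched for 3R. C4 is set relative to C3 in the same bond-forming event, the organised transition state that gives anti adducts with enones leading here to the trans lactone. The step needs C- over O-acylation of the free phenols and addition over quinone methide self-condensation, so 10 is the limiting partner and 15 is added slowly to keep 17 from accumulating.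

Step 8
Reactants: 18 (3R,4R)-4-(4-hydroxyphenyl)-5,7-dimethoxy-3-[(3S,4R)-5,6,7,8-tetramethoxy-4-(4-methoxyphenyl)-2-oxo-3,4-dihydro-2H-chromen-3-yl]-3,4-dihydro-2H-chromen-2-one
Product: 19 (3R,4R)-5,7-dihydroxy-4-(4-hydroxyphenyl)-3-[(3S,4R)-5,6,7,8-tetrahydroxy-4-(4-hydroxyphenyl)-2-oxo-3,4-dihydro-2H-chromen-3-yl]-3,4-dihydro-2H-chromen-2-one
Conditions: BBr3 (excess), CH2Cl2, −78 °C to 0 °C; ice-water quench and extraction under argon, no base
Reagents that add atoms: none
Why: Lewis-acid ether cleavage: boron tribromide complexes each aryl methyl ether oxygen and bromide attacks the methyl group, while aryl lactones tolerate the reagent at low temperature. The acidic, oxygen-free work-up avoids enolisation at C3 and C3' and oxidation of the pentahydroxyphenyl ring.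

## Compound list

1 | 1,2,3,4-tetramethoxybenzene | COc1ccc(OC)c(OC)c1OC | starting material
2 | (2,3,4,5-tetramethoxyphenyl)lithium | [Li]c1cc(OC)c(OC)c(OC)c1OC | intermediate (not isolated)
3 | dimethyl (2,3,4,5-tetramethoxyphenyl)boronate | COB(OC)c1cc(OC)c(OC)c(OC)c1OC | intermediate (not isolated)
4 | 2,3,4,5-tetramethoxyphenol | COc1cc(O)c(OC)c(OC)c1OC | intermediate
5 | 4-methoxybenzaldehyde | COc1ccc(C=O)cc1 | starting material
6 | rac-2,3,4,5-tetramethoxy-6-[(4-methoxyphenyl)(4-methylbenzenesulfonyl)methyl]phenol | COc1ccc(cc1)C(c1c(O)c(OC)c(OC)c(OC)c1OC)S(=O)(=O)c1ccc(C)cc1 | intermediate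
7 | tert-butyl 4-oxobutanoate | CC(C)(C)OC(=O)CCC=O | starting material
8 | (E)-2,3,4,5-tetramethoxy-6-[(4-methoxyphenyl)methylidene]cyclohexa-2,4-dien-1-one | COc1ccc(cc1)/C=C1/C(=O)C(OC)=C(OC)C(OC)=C1OC | intermediate (not isolated)
9 | tert-butyl 2-[(3R,4R)-5,6,7,8-tetramethoxy-4-(4-methoxyphenyl)-2-oxo-3,4-dihydro-2H-chromen-3-yl]acetate (3,4-cis) | CC(C)(C)OC(=O)C[C@H]1C(=O)Oc2c(OC)c(OC)c(OC)c(OC)c2[C@H]1c1ccc(OC)cc1 | intermediate
10 | 2-[(3R,4R)-5,6,7,8-tetramethoxy-4-(4-methoxyphenyl)-2-oxo-3,4-dihydro-2H-chromen-3-yl]acetic acid (3,4-cis) | OC(=O)C[C@H]1C(=O)Oc2c(OC)c(OC)c(OC)c(OC)c2[C@H]1c1ccc(OC)cc1 | intermediate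
11 | rac-2-(4-bromophenoxy)oxane | Brc1ccc(OC2CCCCO2)cc1 | starting material
12 | 2-hydroxy-4,6-dimethoxybenzaldehyde | COc1cc(O)c(C=O)c(OC)c1 | starting material
13 | [4-(oxan-2-yloxy)phenyl]magnesium bromide | Br[Mg]c1ccc(OC2CCCCO2)cc1 | intermediate (not isolated)
14 | 2-{hydroxy[4-(oxan-2-yloxy)phenyl]methyl}-3,5-dimethoxyphenol (mixture of racemic diastereomers) | COc1cc(O)c(C(O)c2ccc(OC3CCCCO3)cc2)c(OC)c1 | intermediate
15 | rac-2-[(4-hydroxyphenyl)(4-methylbenzenesulfonyl)methyl]-3,5-dimethoxyphenol | COc1cc(O)c(C(c2ccc(O)cc2)S(=O)(=O)c2ccc(C)cc2)c(OC)c1 | intermediate
16 | 2,2-dimethylpropanoic 2-[(3R,4R)-5,6,7,8-tetramethoxy-4-(4-methoxyphenyl)-2-oxo-3,4-dihydro-2H-chromen-3-yl]acetic anhydride | CC(C)(C)C(=O)OC(=O)C[C@H]1C(=O)Oc2c(OC)c(OC)c(OC)c(OC)c2[C@H]1c1ccc(OC)cc1 | intermediate (not isolated)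
17 | 4-[(2-hydroxy-4,6-dimethoxyphenyl)methylidene]cyclohexa-2,5-dien-1-one | COc1cc(O)c(C=C2C=CC(=O)C=C2)c(OC)c1 | intermediate (not isolated)
18 | (3R,4R)-4-(4-hydroxyphenyl)-5,7-dimethoxy-3-[(3S,4R)-5,6,7,8-tetramethoxy-4-(4-methoxyphenyl)-2-oxo-3,4-dihydro-2H-chromen-3-yl]-3,4-dihydro-2H-chromen-2-one (unit A trans, unit B cis) | O=C1Oc2cc(OC)cc(OC)c2[C@@H](c2ccc(O)cc2)[C@@H]1[C@H]1C(=O)Oc2c(OC)c(OC)c(OC)c(OC)c2[C@H]1c1ccc(OC)cc1 | intermediate
19 | (3R,4R)-5,7-dihydroxy-4-(4-hydroxyphenyl)-3-[(3S,4R)-5,6,7,8-tetrahydroxy-4-(4-hydroxyphenyl)-2-oxo-3,4-dihydro-2H-chromen-3-yl]-3,4-dihydro-2H-chromen-2-one | O=C1Oc2cc(O)cc(O)c2[C@@H](c2ccc(O)cc2)[C@@H]1[C@H]1C(=O)Oc2c(O)c(O)c(O)c(O)c2[C@H]1c1ccc(O)cc1 | target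

## Step count and least certain steps

Total: 8 steps. Longest linear sequence: 6 steps (1, 2, 3, 4, 7, 8); steps 5 and 6 form a two-step branch that joins at step 7.

**Step 7 (key step, proposed new method).** The likeliest failure is slow enolisation of the alkanoic acyl ammonium. O-acylation of the unhindered phenols, or self-condensation of the quinone methide through its nucleophilic ring A, would then consume the partners before the C–C bond forms; erosion of the anti or facial preference is a second risk. The fallback changes the catalyst class to a carbene, for which alkanoic acyl donors are routine enolate precursors and the addition–lactonisation with ortho-hydroxyphenyl para-quinone methides is known. It sets out from 10 and returns at 18: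
- Carbodiimide esterification of 10 with 4-nitrophenol gives 4-nitrophenyl 2-[(3R,4R)-5,6,7,8-tetramethoxy-4-(4-methoxyphenyl)-2-oxo-3,4-dihydro-2H-chromen-3-yl]acetate F1.
- F1 and 15 are combined with a chiral N-mesityl triazolium salt and i-Pr2NEt in THF. Acyl substitution on F1 gives the acyl azolium, deprotonation gives the azolium enolate, and addition to 17 followed by lactonisation gives 18.
- The price is a less secure C3/C4 relationship, since the sulfur–oxygen lock is absent and a shortfall in anti selectivity could not be corrected by base without endangering C3'. It is therefore held in reserve.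

**Step 3.** Two processes threaten it: direct addition of the carbene-bound acyl anion equivalent of 7 to 8 before the oxidant intercepts it, and one-electron oxidation of the very electron-rich phenoxide of 6 by the quinone. The methoxy group beside the methide carbon could also loosen control of quinone methide geometry and hence the cis selectivity, and prolonged contact with carbonate could epimerise C3. The fallback removes both oxidant and acyl anion equivalent. It sets out from 6 and returns at 9: commercial 4-tert-butoxy-4-oxobutanoic acid is esterified with 4-nitrophenol to give 1-tert-butyl 4-(4-nitrophenyl) butanedioate F2; F2, 6, the same triazolium salt and K2CO3 then generate the azolium enolate by acyl substitution, which annulates with 8 as before.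

**Step 2.** The condensation may stall at the hindered, doubly flanked ring position with the weakly electrophilic anisaldehyde, or the benzylic cation may be captured by a second molecule of 4 instead of sulfinate. The fallback makes the C–C bond stepwise. It sets out from 4 and returns at 6:
- Magnesium-mediated ortho-formylation (MgCl2, Et3N, paraformaldehyde, MeCN, reflux) gives 2-hydroxy-3,4,5,6-tetramethoxybenzaldehyde F3.
- Excess 4-methoxyphenylmagnesium bromide gives rac-2-[hydroxy(4-methoxyphenyl)methyl]-3,4,5,6-tetramethoxyphenol F4.
- Substitution with sulfinate in aqueous formic acid, as in step 6, gives 6.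

**Step 8.** The risks are acyl–oxygen cleavage of the aryl lactones by the boron halide, incomplete cleavage within the four contiguous methoxy groups, and air oxidation of the freed ring B during work-up. The fallback accepts ring opening instead of avoiding it. It sets out from 18 and returns at 19: after BBr3 and aqueous quench, the crude material, in which lactone-opened product is present as (2R,3S)-2-[(R)-(4-hydroxyphenyl)(2,4,6-trihydroxyphenyl)methyl]-3-[(R)-(4-hydroxyphenyl)(2,3,4,5,6-pentahydroxyphenyl)methyl]butanedioic acid F5, is stirred in degassed trifluoroacetic acid at rt. Because each oxygenated ring is symmetric about its benzylic carbon, either ortho hydroxyl closes to the same six-membered lactone.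

## Further compounds

F1 | step 7 | 4-nitrophenyl 2-[(3R,4R)-5,6,7,8-tetramethoxy-4-(4-methoxyphenyl)-2-oxo-3,4-dihydro-2H-chromen-3-yl]acetate | [O-][N+](=O)c1ccc(OC(=O)C[C@H]2C(=O)Oc3c(OC)c(OC)c(OC)c(OC)c3[C@H]2c2ccc(OC)cc2)cc1
F2 | step 3 | 1-tert-butyl 4-(4-nitrophenyl) butanedioate | CC(C)(C)OC(=O)CCC(=O)Oc1ccc(cc1)[N+](=O)[O-]
F3 | step 2 | 2-hydroxy-3,4,5,6-tetramethoxybenzaldehyde | COc1c(O)c(C=O)c(OC)c(OC)c1OC
F4 | step 2 | rac-2-[hydroxy(4-methoxyphenyl)methyl]-3,4,5,6-tetramethoxyphenol | COc1ccc(cc1)C(O)c1c(O)c(OC)c(OC)c(OC)c1OC
F5 | step 8 | (2R,3S)-2-[(R)-(4-hydroxyphenyl)(2,4,6-trihydroxyphenyl)methyl]-3-[(R)-(4-hydroxyphenyl)(2,3,4,5,6-pentahydroxyphenyl)methyl]butanedioic acid | Oc1cc(O)cc(O)c1[C@@H](c1ccc(O)cc1)[C@@H](C(O)=O)[C@@H](C(O)=O)[C@@H](c1c(O)c(O)c(O)c(O)c1O)c1ccc(O)cc1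
A1 | alternative 1 | all-cis 3-[2-(benzyloxy)ethyl]-2,6,7-trimethoxy-4-(4-methoxyphenyl)-3,4-dihydro-2H-chromene-5,8-diol | c1ccccc1COCC[C@H]1[C@@H](OC)Oc2c(O)c(OC)c(OC)c(O)c2[C@H]1c1ccc(OC)cc1
A2 | alternative 1 | 4-hydroxy-2,3-dimethoxy-4-{all-cis 3-[2-(benzyloxy)ethyl]-2-methoxy-4-(4-methoxyphenyl)-3,4-dihydro-2H-pyran-6-yl}cyclobut-2-en-1-one (either configuration at the carbinol carbon) | c1ccccc1COCC[C@H]1[C@@H](OC)OC(C2(O)C(=O)C(OC)=C2OC)=C[C@H]1c1ccc(OC)cc1
A3 | alternative 2 | (3R,4R)-5,7-dihydroxy-4-(4-methoxyphenyl)-3-[5,6,7,8-tetramethoxy-4-(4-methoxyphenyl)-2-oxo-2H-chromen-3-yl]-3,4-dihydro-2H-chromen-2-one (trans) | O=C1Oc2cc(O)cc(O)c2[C@@H](c2ccc(OC)cc2)[C@@H]1C1=C(c2ccc(OC)cc2)c2c(OC)c(OC)c(OC)c(OC)c2OC1=O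
A4 | alternative 2 | 3-(4-methoxyphenyl)-2-[5,6,7,8-tetramethoxy-4-(4-methoxyphenyl)-2-oxo-2H-chromen-3-yl]prop-2-enal (alkene geometry left open) | O=CC(=Cc1ccc(OC)cc1)C1=C(c2ccc(OC)cc2)c2c(OC)c(OC)c(OC)c(OC)c2OC1=O
A5 | alternative 2 | benzene-1,3,5-triol (phloroglucinol) | Oc1cc(O)cc(O)c1
A6 | alternative 3 | (3R,4R)-5,7-dimethoxy-4-(4-methoxyphenyl)-3-[(3S,4R)-5,6,7,8-tetramethoxy-4-(4-methoxyphenyl)-2-oxo-3,4-dihydro-2H-chromen-3-yl]-3,4-dihydro-2H-chromen-2-one | O=C1Oc2cc(OC)cc(OC)c2[C@@H](c2ccc(OC)cc2)[C@@H]1[C@H]1C(=O)Oc2c(OC)c(OC)c(OC)c(OC)c2[C@H]1c1ccc(OC)cc1
A7 | alternative 3 | 4-nitrophenyl 2-[(3S,4R)-5,7-dimethoxy-4-(4-methoxyphenyl)-2-oxo-3,4-dihydro-2H-chromen-3-yl]acetate (trans) | O=C1Oc2cc(OC)cc(OC)c2[C@@H](c2ccc(OC)cc2)[C@@H]1CC(=O)Oc1ccc(cc1)[N+](=O)[O-]
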